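(The earlier runs and the new flask are calculated for substances that don't exist.)

Slowness is what the earlier flasks show: after 60.0 min the epsilon run read 1.7% target and 1.6% trapped intermediate, each with a scatter of 0.5 percentage points. Starting material and partner make the open intermediate; second reagent turns it into target, capture agent into trapped intermediate; protic impurity turns partner into quenched reagent.

| flask | starting material | partner | second reagent | protic impurity | capture agent | temperature | remark | time |
|---|---|---|---|---|---|---|---|---|
| beta | 0.15 M | 0.090 M | 0.23 M | 0.030 M | 3 mM | −25 °C | run made earlier |  |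
| eta | 0.15 M | 0.090 M | 0.55 M | 0.030 M | 3 mM | −14 °C | run made earlier |  |
| epsilon | 0.15 M | 0.090 M | 0.30 M | 0.030 M | 5.3 mM | −25 °C | run made earlier |  |
| Friday's | 0.15 M | 0.0900 M | 0.300 M | 0.0600 M | 3.00 mM | −20 °C |  | 2.0 h |
| Sunday's | 0.15 M | 0.0900 M | 0.300 M | 0.0300 M | 3.00 mM | −20 °C |  | 2.0 h |
| Wednesday's | 0.15 M | 0.0300 M | 0.300 M | 0.0300 M | 6.00 mM | −20 °C |  | 2.0 h |
| Tuesday's | 0.15 M | 0.250 M | 0.200 M | 0.0300 M | 3.00 mM | −20 °C |  | 2.0 h |
| Saturday's | 0.15 M | 0.0900 M | 0.500 M | 0.0300 M | 12.0 mM | −20 °C |  | 2.0 h |
| Monday's | 0.15 M | 0.0900 M | 0.300 M | 0.0100 M | 3.00 mM | −20 °C |  | 2.0 h |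

| run | time / min | target / % | trapped intermediate / % |
|---|---|---|---|
| beta | 5.00 | 0 | 0.4 |
| beta | 8.00 | 0.7 | 1.1 |
| beta | 12.0 | 0.2 | 0.1 |
| beta | 20.0 | 0.5 | 0.5 |
| beta | 40.0 | 0 | 0.6 |
| beta | 60.0 | 1.3 | 0 |
| eta | 4.00 | 0.4 | 0 |
| eta | 12.0 | 1.7 | 0 |
| eta | 20.0 | 2.6 | 1.1 |
| eta | 30.0 | 5.1 | 0.5 |
| eta | 50.0 | 10.2 | 0.4 |
| eta | 60.0 | 13.5 | 2.0 |
| epsilon | 5.00 | 0 | 0 |
| epsilon | 15.0 | 0.1 | 0.4 |
| epsilon | 30.0 | 0.9 | 0.7 |
| epsilon | 40.0 | 0 | 0.4 |
| epsilon | 60.0 | 1.7 | 1.6 |

(readings scatter by 0.5 percentage points)

- the earlier runs were read with a standard deviation of 0.5 percentage points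
- candidate steps: starting material + partner -> open intermediate; second reagent + open intermediate -> target; partner + protic impurity -> quenched reagent; open intermediate + capture agent -> trapped intermediate
- no earlier run changes the charge of protic impurity; that part of a forecast is a guess

* ranking by share of target in all that became target or trapped intermediate, from high to low, at 2.0 h (Friday's / Sunday's / Wednesday's / Tuesday's / Saturday's / Monday's)
* the share of target in all that became target or trapped intermediate of the flask you put first, at 2.0 h
* the share of target in all that became target or trapped intermediate of the flask you put last, at 2.0 h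

Follow one molecule of open intermediate. At its fork, the odds for target are s × second reagent / capture agent, with s the selectivity factor. Summed over a run with second reagent taken as steady, target as a fraction of the starting-material charge is s × (second-reagent charge / starting-material charge) × E, where the exposure E is the logarithm of capture charge over capture left. In the epsilon run the trapped reading leaves 54.7% of the capture agent, so E is 0.603 and s is 0.0141. This is a rough reading, taken at −25 °C and not −20 °C.

My own ladder for Tuesday's flask starts with a guess: protic impurity takes its match of partner first. Next comes capture. The eta run's target grows faster than time, from 1.7% at 12.0 min to 13.5% at 60.0 min, as from a filling pool, so I let exposure grow with time squared and with the partner charge less the impurity charge. Scaled from the epsilon run with no allowance for temperature, that gives Tuesday's flask a reckoned exposure of 8.84 by 2.0 h, and an exposure of one near 40.4 min. Its odds at the start are 0.940, and I reckon trapped intermediate to stop at its ceiling of 2.00% of the starting-material charge. The last rung is target, reckoned at 16.6%, a share of 89.3%. Wednesday's partner charge equals its impurity charge, so for that flask I reckon the share at the start, 41.3%.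

The forecast gives Tuesday's > Monday's > Sunday's > Friday's > Saturday's > Wednesday's, with 66% (50% to 76%) for Wednesday's flask and 94% (90% to 97%) for Tuesday's flask, where it stands above my 89.3%. It notes: “The last two are close; the impurity effect is a guess.”

The simulation gives Tuesday's > Monday's > Sunday's > Friday's > Saturday's > Wednesday's, with 87.4% for Tuesday's flask and 53.7% for Wednesday's.

    starting material + partner → open intermediate (k = 0.0853 M⁻¹ min⁻¹, Ea = 63.0 kJ mol⁻¹)
    second reagent + open intermediate → target (k = 0.0135 M⁻¹ min⁻¹, Ea = 68.0 kJ mol⁻¹)
    partner + protic impurity → quenched reagent (k = 0.747 M⁻¹ min⁻¹, Ea = 46.0 kJ mol⁻¹)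
    open intermediate + capture agent → trapped intermediate (k = 0.769 M⁻¹ min⁻¹, Ea = 43.0 kJ mol⁻¹)
    (constants at −20 °C)

Tuesday's flask kept 0.194% of its capture agent, an exposure of 6.24, lower than reckoned. Its 13.8% target gives s as 0.0166 at −20 °C, above the epsilon reading of 0.0141 at −25 °C. The neighbouring flask, Tuesday's with 0.80 M of second reagent, kept 1.10% of its capture agent, an exposure of 4.51. The same reckoning then gives 40.0% target, and that flask holds 40.6% target beside 1.98% trapped intermediate, a share of 95.4%.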